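**Strategy**

Pyran ring B is disconnected in a formal [3+3] sense into a 1,3-dielectrophile, the finished macrolide arene carrying a benzylic bromide (future C4) next to an aryl bromide (future C8a), and a 1,3-C,O-dinucleophile, the enolate of (4S)-3-acetyl-4-methylbutyrolactone. One copper-catalysed domino operation forms the C3a–C4 bond by C-benzylation and the O9–C8a bond by enolate O-arylation; acid added to the same flask then expels the lactone carbonyl as CO2 and folds the product into the cis-fused ketal. The step exploits that ketal carbon C9a and ring-fusion carbon C3a are the carbonyl and α-carbon of a methyl ketone, and that tetrahydrofuran ring C is a masked γ-butyrolactone.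

Key step: step 8

Remark (locants): the ketal bicycle is numbered as a furo[2,3-b]chromene (O1, C2, C3, C3a, C4, C4a–C8a, O9, C9a). Ring A is the benzene ring, ring B the dihydropyran, ring C the tetrahydrofuran and ring D the twelve-membered lactone. The macrolide is numbered as a 3-oxabicyclo[10.4.0]hexadecane.

Assumption: 4-bromo-2-methoxy-6-methylbenzoic acid and (S)-4-methyloxolan-2-one are taken as catalogue building blocks.

**Route**

Step 1
Reactants: 1 (S)-2-methyloxirane; 2 but-3-enylmagnesium bromide
Product: 3 (S)-hept-6-en-2-ol
Conditions: CuI (10 mol %), THF, −30 → 0 °C; then H2O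
Reagents that add atoms: none
Why: Copper-catalysed Grignard opening of a terminal epoxide at the unsubstituted carbon (SN2), which leaves the stereocentre untouched, so (S) should be retained.

Step 2
Reactants: 4 4-bromo-2-methoxy-6-methylbenzoic acid; 3 (S)-hept-6-en-2-ol
Product: 5 (R)-hept-6-en-2-yl 4-bromo-2-methoxy-6-methylbenzoate
Conditions: PPh3, DIAD, THF, 0 → 25 °C
Reagents that add atoms: none
Why: Mitsunobu esterification, in which the hindered but acidic benzoate attacks the activated carbinol by SN2 and inverts (S) to the (R) ester without reaction at the crowded carbonyl.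

Step 3
Reactants: 5 (R)-hept-6-en-2-yl 4-bromo-2-methoxy-6-methylbenzoate; 6 allyl bromide
Product: 7 (R)-hept-6-en-2-yl 4-bromo-2-(but-3-en-1-yl)-6-methoxybenzoate
Conditions: LiN(iPr)2 (1.1 equiv), THF, −78 °C; then 6, −78 → −40 °C
Reagents that add atoms: none
Why: Lateral lithiation of an ortho-toluate gives the ester-stabilised benzylic anion, which should be alkylated at carbon by allyl bromide; the amide base does not undergo bromine–lithium exchange.

Step 4
Reactants: 7 (R)-hept-6-en-2-yl 4-bromo-2-(but-3-en-1-yl)-6-methoxybenzoate
Product: 8 (4R)-14-bromo-16-methoxy-4-methyl-3-oxabicyclo[10.4.0]hexadeca-1(12),8,13,15-tetraen-2-one (E/Z mixture)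
Conditions: second-generation Grubbs catalyst RuCl2(=CHPh)(PCy3)(H2IMes) (5 mol %), CH2Cl2 (2 mM), 40 °C
Reagents that add atoms: none
Why: Ring-closing metathesis of two terminal alkenes at high dilution should close the twelve-membered ring D with loss of ethylene; the alkene geometry is irrelevant because the double bond is reduced next.

Step 5
Reactants: 8 macrocyclic alkene (E/Z mixture)
Product: 9 (4R)-14-bromo-16-methoxy-4-methyl-3-oxabicyclo[10.4.0]hexadeca-1(12),13,15-trien-2-one
Conditions: H2 (3 atm), RhCl(PPh3)3 (10 mol %), toluene/EtOH, 40 °C
Reagents that add atoms: none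
Why: Homogeneous hydrogenation with RhCl(PPh3)3 should reduce the disubstituted alkene while leaving the aryl bromide, which heterogeneous palladium would cleave.

Step 6
Reactants: 9 bromo macrolide
Product: 10 (4R)-14-bromo-13-(bromomethyl)-16-methoxy-4-methyl-3-oxabicyclo[10.4.0]hexadeca-1(12),13,15-trien-2-one
Conditions: (CH2O)n, 33 % HBr in AcOH, 50 °C
Reagents that add atoms: formaldehyde (as paraformaldehyde) C=O; hydrogen bromide Br
Why: Blanc-type bromomethylation (electrophilic aromatic substitution) should occur at C13, the position para to the methoxy group and ortho to the alkyl chain, in preference to C15, which is only ortho to the methoxy group and lies between it and bromine.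

Step 7
Reactants: 11 (S)-4-methyloxolan-2-one; 12 N-methoxy-N-methylacetamide
Product: 13 (4S)-3-acetyl-4-methyloxolan-2-one (C3 epimers and enol)
Conditions: LiN(SiMe3)2 (1.1 equiv), THF, −78 °C; then 12, −78 → 0 °C; then 1 M HCl
Reagents that add atoms: none
Why: Crossed Claisen acylation of the lactone enolate by a Weinreb amide, whose stable tetrahedral chelate should secure C-acylation; C4 is not acidic and keeps its (S) configuration, and the C3 configuration is of no consequence.

Step 8
Reactants: 10 dibromide; 13 (4S)-3-acetyl-4-methyloxolan-2-one
Product: 17 lasiodiplactone A, via C-benzylated keto lactone 14 (not isolated), via spiro enol ether 15 (not isolated), via keto phenol 16 (not isolated)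
Conditions: Cs2CO3 (3 equiv), 1,4-dioxane, 40 °C; then CuI (10 mol %), 1,10-phenanthroline (20 mol %), 100 °C; then 1 M aq H2SO4, 80 °C; crude product stirred with CSA (5 mol %), toluene, 60 °C
Reagents that add atoms: none
Why: The cesium enolate of 13 is C-benzylated by the benzylic bromide of 10 (SN2) to form the C3a–C4 bond, and the acetyl methyl group, the only enolisable site left in 14, then gives a copper enolate whose oxygen is joined to the ortho aryl carbon by Ullmann-type oxidative addition and C–O reductive elimination (O9–C8a bond), which closes ring B as a six-membered ring from a seven-membered cupracycle and leaves spiro enol ether 15. The closest known reaction type is the CuI-catalysed domino C-benzylation/O-arylation of β-keto esters with 2-bromobenzyl bromides to 4H-chromenes, followed here by the classical acid hydrolysis and decarboxylation of an α-alkyl-α-acetyl-γ-butyrolactone. Aqueous acid hydrates the enol ether, opens the lactone and expels CO2 to give 16, and ring C then closes by 5-exo-trig attack of the primary hydroxyl on the oxocarbenium ion at C9a. C3 comes unchanged from 13, whereas C3a and C9a are set under thermodynamic control because C3a epimerises through the enol of 16 and ketal formation is reversible: the bicycle can only be cis-fused and should place the C3 methyl group on the convex face, trans to C4, as in the xyloketal ketals. The step needs C- over O-alkylation (soft benzylic bromide, chelated cesium β-dicarbonyl enolate in dioxane) and O- over C-arylation of the methyl ketone enolate (copper, unlike palladium, does not α-arylate simple ketone enolates), and the quaternary carbon of 14 rules out any other enolate. The di-ortho-substituted macrolactone should survive carbonate and dilute acid.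

**Compound list**

1 | (S)-2-methyloxirane | C[C@H]1CO1 | starting material
2 | but-3-enylmagnesium bromide | C=CCC[Mg]Br | starting material
3 | (S)-hept-6-en-2-ol | C[C@H](O)CCCC=C | intermediate
4 | 4-bromo-2-methoxy-6-methylbenzoic acid | COc1cc(Br)cc(C)c1C(O)=O | starting material
5 | (R)-hept-6-en-2-yl 4-bromo-2-methoxy-6-methylbenzoate | COc1cc(Br)cc(C)c1C(=O)O[C@H](C)CCCC=C | intermediate
6 | allyl bromide | C=CCBr | starting material
7 | (R)-hept-6-en-2-yl 4-bromo-2-(but-3-en-1-yl)-6-methoxybenzoate | COc1cc(Br)cc(CCC=C)c1C(=O)O[C@H](C)CCCC=C | intermediate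
8 | (4R)-14-bromo-16-methoxy-4-methyl-3-oxabicyclo[10.4.0]hexadeca-1(12),8,13,15-tetraen-2-one (E/Z mixture) | COc1cc(Br)cc2c1C(=O)O[C@H](C)CCCC=CCC2 | intermediate
9 | (4R)-14-bromo-16-methoxy-4-methyl-3-oxabicyclo[10.4.0]hexadeca-1(12),13,15-trien-2-one | COc1cc(Br)cc2c1C(=O)O[C@H](C)CCCCCCC2 | intermediate
10 | (4R)-14-bromo-13-(bromomethyl)-16-methoxy-4-methyl-3-oxabicyclo[10.4.0]hexadeca-1(12),13,15-trien-2-one | COc1cc(Br)c(CBr)c2c1C(=O)O[C@H](C)CCCCCCC2 | intermediate
11 | (S)-4-methyloxolan-2-one | O=C1C[C@H](C)CO1 | starting material
12 | N-methoxy-N-methylacetamide | CC(=O)N(C)OC | starting material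
13 | (4S)-3-acetyl-4-methyloxolan-2-one (C3 epimers and enol) | CC(=O)C1[C@H](C)COC1=O | intermediate
14 | C-benzylated keto lactone: 10 with the benzylic bromine replaced by C3 of 13, quaternary carbon not defined | COc1cc(Br)c(CC3(C(C)=O)[C@H](C)COC3=O)c2c1C(=O)O[C@H](C)CCCCCCC2 | intermediate
15 | spiro enol ether: 2-methylidenechroman (ring B closed) spiro-fused at its C3 to the (4S)-4-methyl-γ-butyrolactone, ring D intact | COc1cc2c(c3c1C(=O)O[C@H](C)CCCCCCC3)CC1([C@H](C)COC1=O)C(=C)O2 | intermediate
16 | keto phenol: (4R)-13-[(3S)-2-acetyl-4-hydroxy-3-methylbutyl]-14-hydroxy-16-methoxy-4-methyl-3-oxabicyclo[10.4.0]hexadeca-1(12),13,15-trien-2-one (side-chain C2 epimers) | COc1cc(O)c(CC(C(C)=O)[C@H](C)CO)c2c1C(=O)O[C@H](C)CCCCCCC2 | intermediate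
17 | lasiodiplactone A | COc1cc2c(c3c1C(=O)O[C@H](C)CCCCCCC3)C[C@H]1[C@H](C)CO[C@@]1(C)O2 | target

**Totals**

Total step count: 8
Longest linear sequence: 7 steps (steps 1, 2, 3, 4, 5, 6 and 8)

**Steps most likely to fail**

Step 8. What may go wrong:
- O-alkylation of the hindered cesium enolate instead of C-alkylation.
- Slow enolisation of the methyl ketone, so that the copper-mediated C–O coupling stalls or gives way to hydrodebromination.
- Incomplete equilibration at the ring fusion, which would leave the epimeric ketal.

Fallback: the sequence is run stepwise and the aryl C–O bond is made by borylation and oxidation instead of enolate arylation. It sets out from 10 and 13 and comes back at 17. Alkylation of 13 with 10 under K2CO3 and NaI in acetone should give 14, which is now isolated. Heating 14 in 1 M aq H2SO4/dioxane at 80 °C should open the lactone and decarboxylate to the bromo ketol F1, present partly as its cyclic hemiketal. Miyaura borylation (B2pin2, PdCl2(dppf), KOAc, dioxane, 90 °C; the weak base gives no ketone enolate) should give the pinacol boronate F2. Oxidation with NaBO3·4H2O in THF/H2O should give phenol 16, which should close to 17 with CSA in toluene at 60 °C.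

Step 6. What may go wrong:
- Attack of the electrophile at the other free ring position.
- Friedel–Crafts self-alkylation of the electron-rich benzylic bromide to diarylmethanes.

Fallback: the carbon is brought in at the aldehyde oxidation level, whose product is deactivated towards further substitution and whose isomers can be separated before the bromide is made. It sets out from 9 and comes back at 10. Rieche formylation (Cl2CHOMe, TiCl4, CH2Cl2, −20 → 0 °C) should give the aldehyde F3. NaBH4 in MeOH at 0 °C should give the benzylic alcohol F4, and PBr3 in CH2Cl2 at 0 °C should give 10.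

Step 3. What may go wrong:
- Deprotonation of the ring position between methoxy and bromine, leading to aryne or halogen-dance pathways.
- Claisen-type self-condensation of the benzylic anion with the ester of a second molecule.

Fallback: the polarity at the benzylic carbon is reversed so that no strong base meets the aryl bromide. It sets out from 4 and comes back at 7. Methylation (MeI, K2CO3, DMF) should give the methyl ester F5. Wohl–Ziegler bromination (NBS, AIBN, PhCF3, 80 °C) should give the benzylic bromide F6. Coupling with allylmagnesium bromide (CuI cat., THF, −78 °C) should give the butenyl ester F7. SN2 demethylation of the hindered ester (LiI, pyridine, 115 °C) should give the butenyl acid F8, and Mitsunobu esterification with 3 (PPh3, DIAD, THF) should give 7.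

Further compounds
F1 | step 8 | bromo ketol: (4R)-13-[(3S)-2-acetyl-4-hydroxy-3-methylbutyl]-14-bromo-16-methoxy-4-methyl-3-oxabicyclo[10.4.0]hexadeca-1(12),13,15-trien-2-one | COc1cc(Br)c(CC(C(C)=O)[C@H](C)CO)c2c1C(=O)O[C@H](C)CCCCCCC2
F2 | step 8 | pinacol boronate: F1 with the bromine replaced by 4,4,5,5-tetramethyl-1,3,2-dioxaborolan-2-yl | COc1cc(B3OC(C)(C)C(C)(C)O3)c(CC(C(C)=O)[C@H](C)CO)c2c1C(=O)O[C@H](C)CCCCCCC2
F3 | step 6 | (4R)-14-bromo-16-methoxy-4-methyl-2-oxo-3-oxabicyclo[10.4.0]hexadeca-1(12),13,15-triene-13-carbaldehyde | COc1cc(Br)c(C=O)c2c1C(=O)O[C@H](C)CCCCCCC2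
F4 | step 6 | (4R)-14-bromo-13-(hydroxymethyl)-16-methoxy-4-methyl-3-oxabicyclo[10.4.0]hexadeca-1(12),13,15-trien-2-one | COc1cc(Br)c(CO)c2c1C(=O)O[C@H](C)CCCCCCC2
F5 | step 3 | methyl 4-bromo-2-methoxy-6-methylbenzoate | COc1cc(Br)cc(C)c1C(=O)OC
F6 | step 3 | methyl 4-bromo-2-(bromomethyl)-6-methoxybenzoate | COc1cc(Br)cc(CBr)c1C(=O)OC
F7 | step 3 | methyl 4-bromo-2-(but-3-en-1-yl)-6-methoxybenzoate | COc1cc(Br)cc(CCC=C)c1C(=O)OC
F8 | step 3 | 4-bromo-2-(but-3-en-1-yl)-6-methoxybenzoic acid | COc1cc(Br)cc(CCC=C)c1C(O)=O
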